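Follow the starting material that is left, not the target made, and ask how fast that fraction falls. The flasks below change the second substrate and hold the starting material and the gas.

| flask | starting material | second substrate | gas | remark | time |
|---|---|---|---|---|---|
| maple | 0.80 M | 0.012 M | 54 mM (held) | run made earlier |  |
| cedar | 0.80 M | 0.79 M | 54 mM (held) | run made earlier |  |
| dawn | 0.80 M | 0.0150 M | 54 mM (held) |  | 6.0 min |
| summer | 0.80 M | 0.0400 M | 54 mM (held) |  | 6.0 min |
| noon | 0.80 M | 0.120 M | 54 mM (held) |  | 6.0 min |
| spring | 0.80 M | 0.400 M | 54 mM (held) |  | 6.0 min |
| midnight | 0.80 M | 1.20 M | 54 mM (held) |  | 6.0 min |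

- maple (time / min: target / %): 0.333: 2; 0.500: 4; 1.00: 7; 1.50: 12; 2.50: 17; 4.00: 28
- cedar (time / min: target / %): 0.333: 0; 0.500: 0; 1.00: 5; 1.50: 8; 2.50: 12; 4.00: 22

(each reading ± 2 percentage points)

- at the start none of the gas is in solution
- "hardly changes" means that all values lie within two and a half points (for a concentration: within two and a half percent of the largest)

- [target] at the end for dawn, summer, noon, spring, midnight, in this order
- how that number moves from the first to the last of them (hardly changes / falls, then rises / rises, then falls / rises all the way / falls all the way)

In the maple run 72.0% of the starting material is left at 4.00 min, and the readings before it lie on a straight line within their scatter of 2 percentage points. So call d the drain, the fraction of the charge lost per minute, and read it as 0.0700 min⁻¹. A straight fall is what chemists call zero order in the starting material.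

Ines holds that the second substrate plays no part, since the cedar run has 65.8 times the charge of the maple run and still climbs at 0.0567 min⁻¹ from 1.00 min on. Her row is flat: 58.0% left at 6.0 min, which is 0.336 M of target.

Tom answers that the cedar run trails the maple run at each reading and shows 0% at 0.500 min. He turns its gap at 4.00 min into time lost at the drain d, 0.857 min as a reading, and assumes that this time grows in proportion to the second substrate. That gives 1.30 min lost in midnight, so 67.1% left and 0.263 M of target. In dawn it gives 0.0163 min lost, which leaves Ines's figure standing there. I side with Tom, with a row that falls gently at first and faster at the high end.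

The forecast takes the same side, with 0.33 M, 0.33 M, 0.32 M, 0.3 M and 0.26 M, falls all the way, though it adds that “the decline is only modestly supported”.

The flask gives 0.326 M, 0.323 M, 0.315 M, 0.289 M and 0.233 M: falls all the way.

    gas ⇌ reagent, rate k1*(csat - [reagent]) (kL = 0.0310 s⁻¹)
    second substrate + reagent ⇌ second product (K = 13.0 M⁻¹, k = 0.0700 M⁻¹ s⁻¹)
    starting material + reagent ⇌ target (K = 280 M⁻¹, k = 0.0690 M⁻¹ s⁻¹)

Dawn has 59% left at 6.00 min, against 58.0% from d, and Ines's flat row serves at the low charges: from dawn to noon the target falls by 1.3 points, where a reading scatters by 2 points, and a percent more second substrate changes the target by −0.0048 percent at dawn and by −0.12 percent at spring. Midnight has 71% left, which at d is 1.86 min lost. In dawn the step between starting material plus reagent and target relaxes, both ways together, with a half-life of 0.332 min, shorter than the run's 6.0 min. At 6.00 min in dawn, reagent is made 1.03 times as fast as it is used up, each step taken net.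

The data are simulated with made-up constants, and the scatter is random.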